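The target is what I wanted at the end of each set-up, and in the closed flask it rose steadily, with the readings at 80 min averaging 4.93%.

| setting | epsilon | zeta | gamma | Tuesday's | Thursday's | Saturday's | Sunday's |
|---|---|---|---|---|---|---|---|
| substrate | 0.11 M | 0.11 M | 0.11 M | 0.11 M | 0.11 M | 0.11 M | 0.11 M |
| partner | 0.143 M | 0.143 M | 0.143 M | 0.143 M | 0.143 M | 0.143 M | 0.143 M (fed, over 64.0 min) |
| free catalyst | 11 mM | 7.4 mM | 16 mM | 11 mM | 11 mM | 11 mM | 11 mM |
| second catalyst | 0.11 mM | 0.11 mM | 0.11 mM | 0.11 mM | 0.11 mM | 0.11 mM | 0.11 mM |
| remark | run made earlier | run made earlier | run made earlier | a single well-mixed tank run continuously and read at steady state, 80 min in it on average | plug flow through a tube for 80 min, no back-mixing | everything together in a closed stirred flask, run for 80 min | all but partner at the start; partner goes in evenly over 64.0 min, the run ends at 80 min |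
| time |  |  |  |  | 80 min | 80 min | 80 min |

| epsilon: time / min | epsilon: target / % | zeta: time / min | zeta: target / % | gamma: time / min | gamma: target / % |
|---|---|---|---|---|---|
| 6.00 | 0.4 | 6.00 | 0.1 | 15.0 | 0.7 |
| 10.0 | 0.7 | 20.0 | 1.2 | 30.0 | 2.1 |
| 20.0 | 1.1 | 30.0 | 1.9 | 50.0 | 2.8 |
| 30.0 | 1.9 | 50.0 | 2.7 | 60.0 | 3.1 |
| 50.0 | 3.3 | 80.0 | 4.7 | 80.0 | 5.1 |
| 80.0 | 5.0 | 90.0 | 5.1 | 90.0 | 5.5 |

(readings scatter by 0.3 percentage points)

- the stated concentrations are those of everything mixed, before any reaction; amounts are the same in each set-up
- the feed brings no volume worth counting
- the earlier runs were made in a closed, stirred flask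

1. the set-up with the highest amount of target at the outlet or at the end, in percent of the substrate put in ("none" if the first two lie within 2 percentage points) (Tuesday's / Thursday's / Saturday's / Sunday's / none)
2. amount of target at the outlet or at the end, in percent of the substrate put in, Tuesday's
3. amount of target at the outlet or at the end, in percent of the substrate put in, Thursday's
4. amount of target at the outlet or at the end, in percent of the substrate put in, Saturday's
5. amount of target at the outlet or at the end, in percent of the substrate put in, Sunday's

I asked first which given number had to be known well. Free catalyst did not: twice the charge moved the reading at that time by 0.4 percentage points, against a scatter of 0.3 points. The vessel mattered little with partner present from the start, since that much target uses hardly any of the partner charge, about 3.79%, so I put Tuesday's, Thursday's and Saturday's near the mean reading. Thursday's and Saturday's hold the same charge for the same time without back-mixing, so I expected these two to tie, and with Tuesday's beside them and Sunday's reckoned no higher I answered none.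

The partner order did matter, and each earlier run started with [partner] at 0.143 M, so the readings do not show it. At zero order Sunday's stays at 4.93%. For first order I used the mean partner fraction 0.600, the [partner] averaged over the run as a share of the whole charge, with the ramp counted at its midpoint and the hold at full level. With a rate proportional to [partner] and otherwise constant in time, the mean replaces the ramp without error, and the partner consumption above is a further correction. I committed to first order as an assumption the readings neither support nor exclude, which gave 2.96% for Sunday's.

The forecast gave 4.9%, 5%, 5% and 4% for Tuesday's, Thursday's, Saturday's and Sunday's, with none as best, calling “Sunday's is the real unknown”, and its Sunday's figure stood above mine. The flasks gave 4.73%, 4.80%, 4.80% and 2.92% in that order, with none as best.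

    second catalyst + open intermediate ⇌ catalyst intermediate (K = 300 L mol⁻¹, k = 360 L mol⁻¹ s⁻¹)
    partner + catalyst intermediate → second catalyst + target (k = 0.0740 L mol⁻¹ s⁻¹)
    substrate + free catalyst → free catalyst + open intermediate (k = 0.300 L mol⁻¹ s⁻¹)

In Sunday's flask, half of the turnover of substrate to open intermediate was done by 3.50 min. At 40.0 min, with [partner] at 61.9% of its charge, 97.0% of the second catalyst sat as catalyst intermediate, the resting state, and the step of partner with catalyst intermediate had behind it 26% of its turnover up to 80 min. Target reached 2.92%, against 2.96% from the mean partner fraction of 0.600. Left until 2.5 h, Sunday's flask had a mean partner fraction of 0.787, which at the pace of the closed-flask readings gave 7.27%, and it stood at 7.06%.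

(The numbers in the tables were generated by integration from invented constants, noise included.)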